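The readings were computed with constants of no real substance.

No constant of this flask is given, so the first one has to be read from the earlier runs, and the cheapest is a ratio.

| flask | substrate | free catalyst | impurity | remark | time |
|---|---|---|---|---|---|
| red | 1.5 M | 15 mM | 4.9 mM | run made earlier |  |
| blue | 1.5 M | 60 mM | 4.9 mM | run made earlier |  |
| violet | 1.5 M | 30 mM | 2.5 mM | run made earlier |  |
| flask | 1.5 M | 30 mM | 4.9 mM |  | 10 min |

| run | time / min | target / % | substrate / % |
|---|---|---|---|
| red | 0.167 | 13.2 | 43.4 |
| red | 0.333 | 18.9 | 26.5 |
| red | 0.500 | 20.7 | 19.7 |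
| red | 1.00 | 21.7 | 10.9 |
| red | 2.00 | 17.9 | 8.4 |
| red | 3.00 | 14.7 | 8.3 |
| red | 6.00 | 10.9 | 5.1 |
| blue | 0.167 | 13.2 | 43.8 |
| blue | 0.333 | 16.3 | 26.4 |
| blue | 0.500 | 17.8 | 18.9 |
| blue | 1.00 | 16.9 | 10.5 |
| blue | 2.00 | 14.7 | 7.5 |
| blue | 3.00 | 13.3 | 6.0 |
| blue | 6.00 | 9.5 | 4.9 |
| violet | 0.167 | 12.8 | 43.3 |
| violet | 0.417 | 18.7 | 22.1 |
| violet | 1.00 | 18.7 | 10.7 |
| violet | 2.50 | 14.7 | 7.5 |
| violet | 6.00 | 10.1 | 5.0 |

(readings scatter by 0.5 percentage points)

- what was read earlier has a scatter of 0.5 percentage points, one standard deviation

- the moment within 10 min at which there is most target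
- the amount of target, in percent of the substrate charged, at that time
- earliest time at which at least nineteen twentieths of that best amount are there, in min
- latest time at which they still are, in min

In red, blue and violet, substrate and target fall together after 1.00 min. The bench rule for such a pair is quasi-equilibrium: target, as a fraction of the charge, stands at a fixed multiple of substrate. Target over substrate at 6.00 min, averaged over red, blue and violet, reads 2.03: this is the late ratio, a reading with the scatter of 0.5 percentage points in it.

| run | target over substrate at 0.167 min | at 1.00 min | at 6.00 min |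
|---|---|---|---|
| red | 0.304 | 1.99 | 2.14 |
| blue | 0.301 | 1.61 | 1.94 |
| violet | 0.296 | 1.75 | 2.02 |

The border of the rule shows in the middle column. At 1.00 min, the ratio has reached 0.980 of the late ratio in red, 0.860 in violet and 0.792 in blue, in the order of their catalyst charges. Violet has the catalyst charge of the flask, and there the rule gives 21.7% of target at that time, more than the 18.7% read. Violet reads 18.7% at 0.417 min and 18.7% at 1.00 min, so its top lies between those times. My reckoning for the flask therefore puts the top between those times too, on the near side of the border, where the rule sets no ceiling: at 0.417 min it gives 44.9% in violet against the 18.7% read. For the height, my reckoning takes violet's 18.7% as the nearest reading.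

The forecast says 19.7% at 0.7 min, in a window from 0.43 min to 1.2 min, its ground being “the geometric midpoint of red and blue, so I averaged them”.

The flask gives 19.9% at 0.681 min, with the window open from 0.418 min to 1.13 min, and this scheme runs in it:

    target + free catalyst ⇌ isomer of the product + free catalyst, rate k1*[free catalyst]*[target] forward; the back reaction follows from the equilibrium constant (K = 0.820, k = 0.370 M⁻¹ s⁻¹)
    free catalyst → spent catalyst A (k = 0.0130 s⁻¹)
    substrate ⇌ target (K = 1.80, k = 0.0230 s⁻¹)
    2 substrate → self-condensation product (k = 0.0320 M⁻¹ s⁻¹)
    free catalyst + impurity → spent catalyst B (k = 62.0 M⁻¹ s⁻¹)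

Substrate and target relax with a half-life of 0.323 min by that step alone, short against the 10 min allowed, yet at the best time the flask stands at a ratio of 1.36, below the late ratio. At 10.0 min, the flask's 3.61% of substrate gives 7.33% of target by the late ratio, and 7.17% stands there. In the neighbour flask charged with 0.60 M of substrate, 7.19% of substrate at 10.0 min gives 14.6%, and 14.0% of target stands there.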